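The runs were computed for an exercise; the scatter is artificial.

The dusk run held 4.00 times the free base of the spring run, yet at 3.00 h their target readings differ by 0.9 percentage points, with a scatter of 0.5 points on each. So you may pool them for the new flask, whose free base lies between theirs.

| setting | spring | dusk | flask |
|---|---|---|---|
| electrophile | 0.10 M | 0.10 M | 0.10 M |
| nucleophile | 0.090 M | 0.090 M | 0.0900 M |
| free base | 0.15 M | 0.60 M | 0.300 M |
| remark | run made earlier | run made earlier |  |
| time |  |  | 4.0 h |

| run | time / h | target / % | side product / % |
|---|---|---|---|
| spring | 0.167 | 2.4 | 0.4 |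
| spring | 0.500 | 7.5 | 1.0 |
| spring | 0.833 | 11.4 | 0 |
| spring | 1.33 | 16.6 | 1.1 |
| spring | 2.00 | 21.1 | 2.7 |
| spring | 2.50 | 23.4 | 4.7 |
| spring | 3.00 | 25.2 | 5.2 |
| dusk | 0.500 | 7.7 | 0 |
| dusk | 1.00 | 13.6 | 0.8 |
| dusk | 1.33 | 16.5 | 1.3 |
| dusk | 2.00 | 20.3 | 4.1 |
| dusk | 2.50 | 24.6 | 4.6 |
| dusk | 3.00 | 26.1 | 5.7 |

(each reading ± 0.5 percentage points)

- in percentages every species weighs as the electrophile in it: one side product counts as two

- concentration of target at 4.0 h, in M
- concentration of side product at 4.0 h, in M
- concentration of electrophile at 4.0 h, in M

Keep the books on the electrophile. At 3.00 h the pooled readings enter target T at 25.6% and side product S at 5.45%, and the balance leaves 68.9% as electrophile. Side product lags target and holds two electrophiles, which suggests that each molecule forms from one target and one electrophile. Then the pooled readings give 10.4 for the ledger ratio L, target made per target lost so far, which is one plus the target concentration over the side-product concentration. Target grows while it is made faster than it is lost, but L counts the run so far, not the present moment.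

The forecast, judging “so the rate is essentially zero order in base”, gives 0.0285 M target, 0.004 M side product and 0.0635 M electrophile. Those imply L = 8.12 at 4.0 h, lower than the pooled 10.4 at 3.00 h, the direction you expect once more target stands exposed to loss.

The flask gives 0.0292 M target, 0.00405 M side product and 0.0627 M electrophile, all within the margin.

    acid set free + free base ⇌ salt of the base, settled at all times (K = 4.50 L mol⁻¹)
    electrophile + target → side product (k = 0.730 L mol⁻¹ h⁻¹)
    electrophile + nucleophile → acid set free + target (k = 1.90 L mol⁻¹ h⁻¹)
    acid set free → by-product carried off (k = 0.120 h⁻¹)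
    nucleophile + acid set free ⇌ protonated nucleophile, settled at all times (K = 160 L mol⁻¹)

The flask's ledger ratio is 8.21, and at 4.00 h target is still made 3.05 times faster than it is used. The largest single brake on target in this flask is the running short of nucleophile, the limiting reagent, with 37.9% of its charge still unbound at 4.00 h: with that running short removed, this flask holds 0.0438 M target instead of 0.0292 M. The neighbour charged with 0.22 M nucleophile gives 0.0584 M target and 0.00551 M side product, so its ledger ratio is higher, at 11.6.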